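**The idea.** If target, once past its peak, drains like a tank through a fixed valve, it follows P(t) = I·exp(−λt), with P the target, I the intercept extended back to time zero, and λ a pseudo-first-order fall constant, read as the logarithm of the ratio of two late readings over the time between them.

| setting | eta | zeta | delta | north-east | south-east |
|---|---|---|---|---|---|
| starting material | 15 mM | 15 mM | 7.5 mM | 15 mM | 15 mM |
| protic impurity | 21 mM | 33 mM | 15 mM | 15.0 mM | 15.0 mM |
| temperature | 30 °C | 42 °C | 30 °C | 35 °C | 50 °C |
| remark | run made earlier | run made earlier | run made earlier |  |  |
| time |  |  |  | 12 min | 12 min |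

| run | time / min | target / % | starting material / % |
|---|---|---|---|
| eta | 1.00 | 46.7 | 34.4 |
| eta | 2.00 | 59.3 | 16.2 |
| eta | 3.00 | 61.6 | 10.4 |
| eta | 6.00 | 59.4 | 7.1 |
| eta | 12.0 | 52.3 | 5.9 |
| zeta | 2.50 | 42.8 | 12.3 |
| zeta | 5.00 | 32.4 | 7.1 |
| zeta | 8.00 | 25.0 | 5.0 |
| zeta | 10.0 | 21.7 | 3.2 |
| zeta | 12.0 | 19.6 | 3.5 |
| delta | 1.00 | 49.6 | 38.0 |
| delta | 3.00 | 71.0 | 8.7 |
| delta | 6.00 | 71.0 | 5.6 |
| delta | 8.00 | 69.8 | 5.4 |
| delta | 12.0 | 67.0 | 5.0 |

(scatter of a reading: 0.3 percentage points)

1. the flask that comes out highest in amount of target, in percent of the starting material charged, or "all alike" when all lie within 1.5 percentage points (north-east / south-east / all alike)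
2. target at the end, in percent of the starting material charged, north-east
3. target at the end, in percent of the starting material charged, south-east

- a species is counted by the starting material in it: one side product or homo dimer counts as two
- what was read earlier has a scatter of 0.3 percentage points, one standard deviation
- on the list of suspects stand: starting material + target -> side product; starting material <-> target + by-product; 2 starting material -> homo dimer; starting material + protic impurity -> quenched substrate

**The falls.** Eta's last two readings gave λ = 0.0212 min⁻¹, my fall constant, and zeta from its second reading on gave 0.0718 min⁻¹. Both runs had the same charge of starting material, so I divided each λ by its protic impurity and took the remaining factor of 2.15 as the effect of going from 30 °C to 42 °C, with ln λ straight in temperature.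

**The intercepts.** The same lines extended back gave I = 67.5% in eta and 46.4% in zeta. Treating ln I the same way gave 57.7% for north-east and 36.1% for south-east.

**The chain's end.** With impurity at 15.0 mM, λ came to 0.0209 min⁻¹ in north-east and 0.0544 min⁻¹ in south-east. So at 12 min I reckoned target at 44.9% in north-east, above the 18.8% of south-east.

**Weak link.** Eta and zeta changed impurity and temperature together, so the proportion to impurity was an assumption. Without it my figures became 37.8% and 5.18%. Delta, at eta's temperature with less impurity, fell at 0.00966 min⁻¹, slower than eta, though its charge was lower too. Two settings differed there, so delta pointed the same way without proving the proportion; I kept it and committed to 44.9% and 18.8%.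

**The forecast.** It named north-east, with 52.5% and 25%, both higher than my figures. Of the hot flask it said: “More free starting material means faster quenching”.

**The result.** North-east ended at 45.8% and south-east at 14.4%, so north-east stood higher, as the forecast had named it.

    starting material + target → side product (k = 0.0450 M⁻¹ s⁻¹, Ea = 71.0 kJ mol⁻¹)
    starting material ⇌ target + by-product (K = 0.0390 M, k = 0.0230 s⁻¹, Ea = 84.0 kJ mol⁻¹, ΔH = −73.0 kJ mol⁻¹)
    2 starting material → homo dimer (k = 0.100 M⁻¹ s⁻¹, Ea = 57.0 kJ mol⁻¹)
    starting material + protic impurity → quenched substrate (k = 0.240 M⁻¹ s⁻¹, Ea = 44.0 kJ mol⁻¹)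
    (constants at 35 °C)

**The fall.** From 6.00 min to 12.0 min north-east's target fell with λ = 0.0298 min⁻¹, faster than my 0.0209 min⁻¹. In north-east at 0.217 min, target fell back 4.7 times faster than it went on. In north-east at 12.0 min the forward step alone used starting material at 9.3 times the rate of quenching, and the half-life of starting material by quenching alone stood at 4.7 min. For the same flask at 60 °C, my fall rule gave 7.67%. That flask ended with target at 4.58%.

The earlier runs and the new flask were computed with made-up constants; scatter was added.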